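At 8.0 h I read Thursday's flask and had to say how much product stood in it, and whether waiting, taking out product or adding catalyst gained anything.

all flasks: substrate 1.7 M; free catalyst 0.2 mol%

| run | reagent | remark | time |
|---|---|---|---|
| Thursday's | 0.50 equiv | the very flask that is asked about, followed so far |  |
| Friday's | 0.75 equiv | run made earlier |  |
| flask | 0.500 equiv |  | 8.0 h |

- Thursday's (time / h: product / %, substrate / %): 0.667: 41.0, 63.7; 1.33: 49.6, 49.4; 2.50: 50.6, 50.5; 4.00: 52.3, 49.4; 8.00: 48.9, 50.1
- Friday's (time / min: product / %, substrate / %): 3.00: 4.9, 96.2; 5.00: 6.9, 94.0; 10.0: 14.3, 85.1; 20.0: 28.5, 72.3; 40.0: 45.8, 53.5

(readings scatter by 1 percentage point)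

- alder: change nothing and wait 15 h more
- cedar: at 8.0 h take out 90% of the product then present, then wait 15 h
- larch: at 8.0 h add free catalyst, 50.0% of the amount charged, then wait 15 h

- product, in percent of the substrate first charged, at 8.0 h
- the remedy with the largest gain of product, or "none" below 2 percentage points (alder / cedar / larch / none)
- product present, with what was taken out counted in, in percent of the substrate first charged, after alder
- product present, with what was taken out counted in, in percent of the substrate first charged, after cedar

- product that was removed still counts
- additions bring no volume worth counting

I bracketed the product in Thursday's flask. Taking one reagent per product, a charge of 0.500 equiv pays for 50.0% of the substrate as product, and this reagent ceiling was my bound from above. Time did not look short: at the pace of Friday's first 10.0 min, 14.3% in that time, the ceiling fills in 35.0 min, so 8.0 h holds about 13.7 such spans. From below I took Thursday's readings from 1.33 h on, which average 50.3% and show no drift. Two standard errors of that mean come to 1 percentage point, which puts the floor at 49.3%. I committed to the ceiling itself, with no gain from any option.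

The forecast, which said “the reagent has simply run out”, gave 50.3% now, 50.3% after alder, 50.3% after cedar and none as the best remedy, so its figure for now stood 0.3 points above my bracket, less than the scatter of one reading.

Thursday's flask gave 50.0% at 8.0 h, 50.0% after alder and 50.0% after cedar, larch gained 0 points, and the best remedy was none; the ceiling held.

    substrate + free catalyst → catalyst intermediate A (k = 0.120 /M/s)
    reagent + catalyst intermediate A ⇌ catalyst intermediate B (K = 0.730 /M, k = 3.00 /M/s)
    catalyst intermediate B → free catalyst + product (k = 0.780 /s)

With reagent held at its charge, the same flask reached >99.9% against 50.0% as run, so the falling level of reagent is what stopped it. Reagent was the limiting reagent: 0% of its charge stood at 8.00 h, with 49.8% of the substrate still free. A neighbour flask with 0.300 equiv of reagent has a ceiling of 30.0%, and it gave 30.0%.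

The runs come from a simulation for an exercise, noise included.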